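## The problem

CNP0182929.1 (36) is a rearranged clerodane. A trans-fused decalin (ring A: C5–C6–C7–C8–C9–C10; ring B: C10–C1–C2–C3=C4–C5) carries a γ-lactone across C4/C5 (C5–C19–O–C18(=O)–C4). A seven-membered ketone ring C (C10–C1–C16–C13–C12–C11–C9) is fused through C13/C16 to a furan (O–C15=C14–C13=C16).

Seven stereocentres must be set: the vicinal pair C8 (tertiary) and C9 (quaternary), the quaternary C5, the ring-fusion carbons C10 and C1, and the carbinol carbons C7 (axial acetate) and C2 (equatorial allylic alcohol). Only C8/C9 need an external source of chirality. Once C9 is fixed it can dictate C5, but only if its C11 arm is held in the plane of ring B. The two axial β groups on C5 and C9 then steer hydride at C7, C10 follows from the stereoelectronics of a dissolving-metal reduction, C1 is epimerisable next to the C2 ketone, and C2 follows from axial hydride attack.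

C10 lies between two quaternary carbons, so a C1=C10 double bond in any precursor cannot be expected to hydrogenate on a catalyst surface. The electron-rich furan does not tolerate strong electrophiles or oxidants, and the γ-hydroxy-α,β-unsaturated lactone is prone to elimination and conjugate addition and should appear last.

The enabling feature is that the six carbons of ring B, with oxygen on C2, the carboxyl carbon C18 on C4 and the oxygenated methylene C19 on C5, are those of a 6-hydroxyphthalide. C5 is para to the C2 oxygen, so C-alkylation of the phenolate at C5 by a C6 electrophile tethered through C9 gives the quaternary centre, ring A and the oxidation pattern of ring B in one step.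

## Retrosynthesis

**C2 last.** 36 is traced to the C2 ketone 35. No skeletal bond is cut; only the C2–H bond is added, by a Luche reduction. This comes last because the allylic alcohol next to the unsaturated lactone is the most fragile part of the target. The forward step must distinguish the ene-dione-type C2 ketone from the C12 furyl ketone (a vinylogous ester) and deliver hydride axially.

**C3=C4 stored as a carbinol; C10 and C1 by electron transfer.** 35 is traced through the trans-fused diol 33 to the enone 31. The bonds added are C10–H and C1–H. The C3=C4 bond is more easily reduced than C1=C10, so it cannot stay in place. Hydrogenating it and dehydrogenating later was set aside, because in the saturated ketone C1–H (next to the C2 ketone and the acylfuran) is far more acidic than C3–H, and enolate-based dehydrogenation would regenerate C1=C10. Instead C3=C4 is carried as a C4 carbinol β to the C2 ketone. It is inert to dissolved lithium as its alkoxide and can later eliminate only toward C3.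

**From the dienone to 31.** 31 is traced through the β-hydroxy ketone 30 and the epoxide 29 to the dienone 28. Nucleophilic epoxidation picks the doubly activated C3=C4 bond, SmI2 opens the oxirane at C3, and borohydride reduces C7 while C2 is still a hindered conjugated ketone. Reducing C7 later would leave two saturated cyclohexanones to be told apart.

**Key cut, C5–C6.** 28 is traced to the phenolic bromomethyl ketone 26. This cut removes ring A and the C5 stereocentre and returns a flat arene whose substituents can be placed by aromatic chemistry. A free C11 arm on C9 would leave two chair transition states of similar energy, differing only in whether CH3 or the C11 methylene lies in the arene plane. Ring C is therefore already closed in 26: C11 is pinned in the plane, C6 can approach C5 only from the face opposite the C9 methyl, and attack at the furan-bearing C1 is excluded. The forward step needs only a carbonate base.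

**C6–C7 and C12–C13.** 26 comes from the silyl ether 25 and this from the acid 22 (diazo ketone homologation adds C6). 22 comes from the benzyl ester 21, whose ring C is cut at C12–C13 to the acid 19 (Friedel–Crafts acylation at the furan β-carbon). Closing ring C at C11–C12 instead would need a neopentyl carbanion attacking a furan ester in the presence of other carbonyl groups. The chosen cut uses the furan as nucleophile while it is still electron-rich and leaves it deactivated for all later steps.

**C12 from a vinyl group.** 19 is traced through the alcohol 18 and the benzyl ester 16 to the pentenoic acid 15. The vinyl group of 15 supplies C11 and C12 by anti-Markovnikov hydration and oxidation. The benzyl ester keeps the C7 carboxyl apart from the C12 carboxyl, which is needed because both could reach the furan through a seven-membered ring.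

**C8–C9 by [3,3].** 15 is traced to the allylic propanoate 13. An enantioselective Ireland–Claisen rearrangement forms the C8–C9 bond and both stereocentres, the quaternary one included, from an achiral ester. The forward step needs the E alkene, the E(O) enolate and a chiral boron controller.

**C9–C10 by cross-coupling.** 13 comes from the allylic alcohol 11 and propanoyl chloride 12. 11 is cut at the aryl–alkenyl bond to the triflate 10 and the alkenylboronate 2, which is made from but-2-yn-1-ol 1. C10 is meta to the phenol oxygen and cannot be reached by electrophilic substitution, so a second phenol is placed there and used as its triflate.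

**The arene.** 10 is traced through the phthalide phenol 9 and the silyl ether 7 to the biaryl 6, which is cut at C1–C16 to the bromide 4 and the furylboronate 5. 4 comes from methyl 4-bromo-3,5-dihydroxybenzoate 3 by ortho-formylation, which adds C19. The symmetry of 3 puts bromine between the two oxygens without a regiochemical choice, and the hydrogen bond of the new aldehyde distinguishes the two phenols.

## Roads not taken

Alternative 1: The furan and ring C are cut together at C16–C13 and C15–C14. Forward, the oxazolyl ynone A2 is heated; the 4-methyloxazol-5-yl group on C1 adds across the terminal ynone on the C9 arm, the bridged adduct loses its nitrile bridge, and the C2 silyl ether A1 of the target results. Its merits are that the furan appears only at the end, never meets acid or oxidant, and two rings form in one neutral step. Its weakness is that A2 already contains all seven stereocentres, the trans-decalin and the unsaturated lactone, so the hard part is only postponed. The cycloaddition also passes through a seven-membered tether, and A2 combines a terminal ynone with a C1–H that can eliminate the C2 silyloxy group on heating. In furan handling this road is better than the chosen one. The chosen plan sets against it that its furan does work: it closes ring C early, it blocks C1, and its bridge fixes the configuration of C5.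

Alternative 2: Rings A and B are cut together at C5–C10 and C1–C2. Forward, the triene A4 (a silyloxy dienoate and an E-vinylfuran in one chain) undergoes an intramolecular Diels–Alder reaction to the trans-decalin A3. This is the most economical ring construction of all: two rings and four stereocentres in one step, the trans fusion formed directly, no dissolving metal. For this target, however, the diene terminus C5 is fully substituted and the dienophile carbon C10 is attached to a quaternary carbon, so forcing conditions are needed with a furan that is itself a diene. Facial control rests on the small difference between CH3 and CH2OSi on C9. A3 emerges with the wrong C2 configuration, a ketal at C7 and ring C still open at C11–C12. The chosen plan is longer in ring-forming steps, but it forms its key bond by an SN2 reaction of a phenolate, fixes C5 by a ring constraint, and needs no inversion at C2.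

Alternative 3: Ring B is cut at C4–C5. Forward, zerovalent palladium inserts into the C4–Br bond of the bromoacrylate A6, the C5 aldehyde enolate binds, and reductive elimination gives the decalin aldehyde ester A5. The merit is real: the C3=C4 enoate arrives at the right oxidation level, so the detour through a C4 carbinol that the chosen plan needs is avoided, and C10 is already sp3. Against it, ring A with four contiguous stereocentres, including quaternary C9, must be made first without help from an arene. α-Alkenylation of an aldehyde enolate to a quaternary centre competes with aldol chemistry. Most seriously, C1 of A5 is a bare methylene, so the furan and ring C would have to be attached next to the C2 oxygen afterwards. The chosen plan carries the C1–furan bond from the first aromatic steps.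

Key step: step 17

Assumption: atom numbers are those defined in the first section; β is the face of the decalin that carries C19, α the opposite face.

Assumption: in step 9 the (R,R)-bromoborane with Et3N in toluene/hexane is taken to give the E(O) boron ketene acetal and the (2S,3S) acid; if the sense of induction is the opposite one, the (S,S) reagent is used and nothing else changes.

## Route

Step 1
Reactants: 1 but-2-yn-1-ol
Product: 2 (2Z)-3-(4,4,5,5-tetramethyl-1,3,2-dioxaborolan-2-yl)but-2-en-1-ol
Conditions: B2pin2, CuCl (5 mol %), PCy3, NaOt-Bu (cat.), MeOH, toluene, rt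
Reagents that add atoms: bis(pinacolato)diboron, CC1(C)OB(OC1(C)C)B1OC(C)(C)C(C)(C)O1
Why: Copper-catalysed borylcupration–protonation of the alkyne (formal hydroboration) places boron on the carbon remote from the hydroxymethyl group; syn delivery of B and H fixes the Z geometry (methyl cis to CH2OH).

Step 2
Reactants: 3 methyl 4-bromo-3,5-dihydroxybenzoate
Product: 4 methyl 4-bromo-2-formyl-3,5-dihydroxybenzoate
Conditions: MgCl2, Et3N, (CH2O)n, MeCN, reflux; aq. HCl
Reagents that add atoms: paraformaldehyde (formaldehyde), C=O
Why: Magnesium-mediated ortho-formylation of a phenol (Casnati–Skattebøl reaction); the only free ortho carbon is also para to the second phenol, the symmetry of 3 allows one product, and the new aldehyde deactivates the ring against a second formylation.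

Step 3
Reactants: 4 methyl 4-bromo-2-formyl-3,5-dihydroxybenzoate; 5 2-(furan-2-yl)-4,4,5,5-tetramethyl-1,3,2-dioxaborolane
Product: 6 methyl 2-formyl-4-(furan-2-yl)-3,5-dihydroxybenzoate
Conditions: Pd(OAc)2 (3 mol %), SPhos, K3PO4, dioxane/H2O, 80 °C
Reagents that add atoms: none
Why: Suzuki–Miyaura coupling of a di-ortho-substituted aryl bromide, for which a biarylphosphine ligand is suited; the bromide is the only halide present and the small hydroxyl groups flank it, so the coupling is run before the bulky silyl group is introduced.

Step 4
Reactants: 6 methyl 2-formyl-4-(furan-2-yl)-3,5-dihydroxybenzoate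
Product: 7 methyl 2-formyl-4-(furan-2-yl)-3-hydroxy-5-[(triisopropylsilyl)oxy]benzoate
Conditions: TIPSCl (1.05 equiv), imidazole, DMF, 0 °C
Reagents that add atoms: triisopropylsilyl chloride, CC(C)[Si](Cl)(C(C)C)C(C)C
Why: Selective silylation of the phenol para to the aldehyde; the ortho phenol is held in a hydrogen bond to the formyl oxygen and is less nucleophilic, as in 2,4-dihydroxybenzaldehydes.

Step 5
Reactants: 7 methyl 2-formyl-4-(furan-2-yl)-3-hydroxy-5-[(triisopropylsilyl)oxy]benzoate
Product: 9 5-(furan-2-yl)-4-hydroxy-6-[(triisopropylsilyl)oxy]-2-benzofuran-1(3H)-one, via hydroxymethyl ester 8 (not isolated)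
Conditions: NaBH4, MeOH/THF, 0 °C; then AcOH, rt
Reagents that add atoms: none
Why: Borohydride reduces the aldehyde and not the ester; the benzylic alcohol lactonises onto the neighbouring methyl ester to the phthalide, which fixes C19 and C18.

Step 6
Reactants: 9 5-(furan-2-yl)-4-hydroxy-6-[(triisopropylsilyl)oxy]-2-benzofuran-1(3H)-one
Product: 10 5-(furan-2-yl)-1-oxo-6-[(triisopropylsilyl)oxy]-1,3-dihydro-2-benzofuran-4-yl trifluoromethanesulfonate
Conditions: Tf2O, pyridine, CH2Cl2, −78 → 0 °C
Reagents that add atoms: trifluoromethanesulfonic anhydride, O=S(=O)(OS(=O)(=O)C(F)(F)F)C(F)(F)F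
Why: O-Sulfonylation of the remaining free phenol turns the C10 oxygen into a leaving group for cross-coupling.

Step 7
Reactants: 10 5-(furan-2-yl)-1-oxo-6-[(triisopropylsilyl)oxy]-1,3-dihydro-2-benzofuran-4-yl trifluoromethanesulfonate; 2 (2Z)-3-(4,4,5,5-tetramethyl-1,3,2-dioxaborolan-2-yl)but-2-en-1-ol
Product: 11 5-(furan-2-yl)-4-[(2E)-4-hydroxybut-2-en-2-yl]-6-[(triisopropylsilyl)oxy]-2-benzofuran-1(3H)-one
Conditions: Pd(OAc)2 (5 mol %), SPhos, K3PO4, THF/H2O (10:1), 50 °C
Reagents that add atoms: none
Why: Suzuki–Miyaura coupling of an aryl triflate with an alkenylboronate proceeds with retention of alkene geometry, so the aryl group ends trans to CH2OH (E); the hindered di-ortho-substituted triflate calls for the biarylphosphine ligand.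

Step 8
Reactants: 11 5-(furan-2-yl)-4-[(2E)-4-hydroxybut-2-en-2-yl]-6-[(triisopropylsilyl)oxy]-2-benzofuran-1(3H)-one; 12 propanoyl chloride
Product: 13 (2E)-3-{5-(furan-2-yl)-1-oxo-6-[(triisopropylsilyl)oxy]-1,3-dihydro-2-benzofuran-4-yl}but-2-en-1-yl propanoate
Conditions: pyridine, DMAP (cat.), CH2Cl2, 0 °C
Reagents that add atoms: none
Why: Acylation of the primary allylic alcohol; the propanoyl group supplies C7, C8 and the C8 methyl.

Step 9
Reactants: 13 (2E)-3-{5-(furan-2-yl)-1-oxo-6-[(triisopropylsilyl)oxy]-1,3-dihydro-2-benzofuran-4-yl}but-2-en-1-yl propanoate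
Product: 15 (2S,3S)-3-{5-(furan-2-yl)-1-oxo-6-[(triisopropylsilyl)oxy]-1,3-dihydro-2-benzofuran-4-yl}-2,3-dimethylpent-4-enoic acid, via boron ketene acetal 14 (not isolated)
Conditions: (4R,5R)-2-bromo-1,3-bis{[3,5-bis(trifluoromethyl)phenyl]sulfonyl}-4,5-diphenyl-1,3,2-diazaborolidine (1.3 equiv), Et3N, toluene/hexane, −78 °C; then −20 → 4 °C; aq. work-up
Reagents that add atoms: none
Why: Enantioselective Ireland–Claisen rearrangement through a chiral boron ketene acetal; in the chair transition state the E alkene puts the aryl group equatorial and the C9 methyl axial, and the E(O) enolate puts the C8 methyl axial, which gives the C8 methyl syn to the C9 methyl and anti to the aryl group. The sulfonamide ligand on boron selects the enantiotopic face, so C8 and C9 are set together with the new C8–C9 bond.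

Step 10
Reactants: 15 (2S,3S)-3-{5-(furan-2-yl)-1-oxo-6-[(triisopropylsilyl)oxy]-1,3-dihydro-2-benzofuran-4-yl}-2,3-dimethylpent-4-enoic acid
Product: 16 benzyl (2S,3S)-3-{5-(furan-2-yl)-1-oxo-6-[(triisopropylsilyl)oxy]-1,3-dihydro-2-benzofuran-4-yl}-2,3-dimethylpent-4-enoate
Conditions: BnBr, KHCO3, DMF, rt
Reagents that add atoms: benzyl bromide, BrCc1ccccc1
Why: O-Alkylation of the carboxylate under bicarbonate conditions, which spare the aryl silyl ether; the ester keeps the C7 carboxyl out of the later acylation and is removable by hydrogenolysis.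

Step 11
Reactants: 16 benzyl (2S,3S)-3-{5-(furan-2-yl)-1-oxo-6-[(triisopropylsilyl)oxy]-1,3-dihydro-2-benzofuran-4-yl}-2,3-dimethylpent-4-enoate
Product: 18 benzyl (2S,3S)-3-{5-(furan-2-yl)-1-oxo-6-[(triisopropylsilyl)oxy]-1,3-dihydro-2-benzofuran-4-yl}-5-hydroxy-2,3-dimethylpentanoate, via alkylborane 17 (not isolated)
Conditions: 9-BBN, THF, 0 °C → rt; then NaBO3·4H2O, H2O, rt
Reagents that add atoms: sodium perborate, [Na+].[Na+].O[B-]1(O)OO[B-](O)(O)OO1
Why: Hydroboration–oxidation; 9-BBN adds boron to the terminal carbon of the vinyl group on the quaternary centre and leaves esters, lactone and furan alone. The near-neutral perborate work-up limits δ-lactonisation of the hydroxy ester, which is taken on without delay.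

Step 12
Reactants: 18 benzyl (2S,3S)-3-{5-(furan-2-yl)-1-oxo-6-[(triisopropylsilyl)oxy]-1,3-dihydro-2-benzofuran-4-yl}-5-hydroxy-2,3-dimethylpentanoate
Product: 19 (3S,4S)-5-(benzyloxy)-3-{5-(furan-2-yl)-1-oxo-6-[(triisopropylsilyl)oxy]-1,3-dihydro-2-benzofuran-4-yl}-3,4-dimethyl-5-oxopentanoic acid
Conditions: TEMPO (20 mol %), PhI(OAc)2 (2.2 equiv), MeCN/H2O (1:1), rt
Reagents that add atoms: water, O
Why: Oxoammonium-mediated oxidation of the primary alcohol through the aldehyde hydrate to the acid under near-neutral conditions, chosen over chromium or ruthenium oxidants because of the electron-rich furan.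

Step 13
Reactants: 19 (3S,4S)-5-(benzyloxy)-3-{5-(furan-2-yl)-1-oxo-6-[(triisopropylsilyl)oxy]-1,3-dihydro-2-benzofuran-4-yl}-3,4-dimethyl-5-oxopentanoic acid
Product: 21 tetracyclic keto benzyl ester (8S,9S; ring C closed through C12–C13), via acid chloride 20 (not isolated)
Conditions: (COCl)2, DMF (cat.), CH2Cl2, 0 °C; then SnCl4 (1.1 equiv), CH2Cl2 (0.01 M), −78 → −20 °C
Reagents that add atoms: none
Why: Intramolecular Friedel–Crafts acylation of the furan; the β-carbon C13 is the only furan position the C12 acylium can reach (seven-membered ring), dilution suppresses intermolecular attack at the free α-carbon, and the ester carbonyl of C7 does not acylate. The product furan is a vinylogous ester and is deactivated for the rest of the route.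

Step 14
Reactants: 21 tetracyclic keto benzyl ester (8S,9S; ring C closed through C12–C13)
Product: 22 tetracyclic keto acid (8S,9S)
Conditions: H2 (1 atm), 10% Pd/C, EtOAc, rt
Reagents that add atoms: none
Why: Hydrogenolysis of the benzyl ester; the acylated furan, the aryl silyl ether and the phthalide are not reduced under these neutral conditions.

Step 15
Reactants: 22 tetracyclic keto acid (8S,9S)
Product: 25 bromomethyl ketone silyl ether (8S,9S; C7 ketone bearing C6H2Br; C2–OTIPS), via acid chloride 23 (not isolated), via diazo ketone 24 (not isolated)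
Conditions: 1-chloro-N,N,2-trimethylprop-1-en-1-amine, CH2Cl2, 0 °C; Me3SiCHN2, MeCN/THF, 0 °C → rt; then 48% aq. HBr, 0 °C
Reagents that add atoms: (trimethylsilyl)diazomethane, C[Si](C)(C)C=[N+]=[N-]; hydrogen bromide, Br
Why: Arndt–Eistert-type acylation of a diazoalkane followed by hydrobromination of the diazo ketone adds C6 and the leaving group; the acid chloride is made without base and no enolisable intermediate is exposed to base, so C8 keeps its configuration.

Step 16
Reactants: 25 bromomethyl ketone silyl ether (8S,9S; C7 ketone bearing C6H2Br; C2–OTIPS)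
Product: 26 bromomethyl ketone phenol (8S,9S; free C2–OH)
Conditions: TBAF, AcOH (1:1.1), THF, −20 → 0 °C
Reagents that add atoms: none
Why: Fluoride cleavage of the aryl silyl ether; the acetic acid buffer protonates the phenolate as it forms, so the phenol can be isolated before the cyclisation is triggered.

Step 17
Reactants: 26 bromomethyl ketone phenol (8S,9S; free C2–OH)
Product: 28 pentacyclic dienone (ring A closed; C7 ketone; C2 dienone with C1=C10 and C3=C4; C19 β), via cesium phenolate 27 (not isolated)
Conditions: Cs2CO3 (1.5 equiv), MeCN (0.005 M), 0 °C → rt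
Reagents that add atoms: none
Why: Cs2CO3 deprotonates the C2 phenol, and phenolate 27 displaces bromide from C6 of the tethered α-bromo ketone through its para carbon C5 in an SN2 reaction, leaving the cross-conjugated cyclohexa-2,5-dienone. The closest known reaction type is the base-mediated intramolecular para-C-alkylation of phenolates by tethered halides to 4,4-disubstituted cyclohexadienones. Ring A closes in the 6-exo-tet mode (C5 onto the exocyclic C6–Br bond; tether C6–C7–C8–C9–C10). The only new stereocentre is C5: ring C holds C11 in the plane of the arene, so the C9 methyl and the C8 arm lie on opposite faces, C6 can reach C5 only from the face of C8, and C19 is pushed to the face of the C9 methyl (β). The step needs C- over O-alkylation and para over ortho attack; the phenolate oxygen and C3 cannot reach C6, attack at the furan-bearing C1 would create a bridged dienone with a double bond at the one-carbon bridge, and high dilution suppresses intermolecular O-alkylation. An α-bromo ketone is a far better SN2 electrophile than a simple primary bromide, so carbonate at or below room temperature should suffice, which protects the epimerisable C8 centre and the lactone.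

Step 18
Reactants: 28 pentacyclic dienone (ring A closed; C7 ketone; C2 dienone with C1=C10 and C3=C4; C19 β)
Product: 29 3α,4α-epoxide of the dienone
Conditions: t-BuOOH, DBU (cat.), CH2Cl2, −20 → 0 °C
Reagents that add atoms: tert-butyl hydroperoxide, CC(C)(C)OO
Why: Weitz–Scheffer nucleophilic epoxidation; the peroxide anion adds only to C3=C4, which is activated by both the C2 ketone and the lactone carbonyl and has a free CH terminus, while the tetrasubstituted C1=C10 bond is shielded. The α-epoxide keeps the lactone cis-fused, but either epimer would serve because C3 and C4 become sp2 again in step 22.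

Step 19
Reactants: 29 3α,4α-epoxide of the dienone
Product: 30 4α-hydroxy ketone (C3 methylene; C4–OH β to the C2 ketone; C1=C10 intact)
Conditions: SmI2 (2.2 equiv), THF/MeOH, −90 °C
Reagents that add atoms: none
Why: Reductive opening of an α,β-epoxy ketone by SmI2: electron transfer to the C2 carbonyl, cleavage of the C3–O bond and protonation of the samarium enolate by methanol give the β-hydroxy ketone, while isolated and furyl ketones are inert without additives at this temperature. The C4 hydroxyl now stores the C3=C4 unsaturation.

Step 20
Reactants: 30 4α-hydroxy ketone (C3 methylene; C4–OH β to the C2 ketone; C1=C10 intact)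
Product: 31 4α,7β-diol (axial C7–OH; C2 enone)
Conditions: NaBH4, MeOH/THF, −40 °C
Reagents that add atoms: none
Why: Hydride reduction of the saturated C7 ketone; its β face is blocked by the syn-axial C19 methylene and C9 methyl, so hydride enters from the α (equatorial) side and the alcohol is axial. The tetrasubstituted conjugated C2 ketone and the vinylogous-ester C12 ketone are much less electrophilic at −40 °C.

Step 21
Reactants: 31 4α,7β-diol (axial C7–OH; C2 enone)
Product: 33 trans-fused 4α,7β-dihydroxy 2,12-diketone (1β-H, 10α-H), via trilithium enolate 32 (not isolated)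
Conditions: LiN(SiMe3)2 (2.1 equiv), THF, −78 °C; then Li (2.5 equiv), NH3(l)/THF, t-BuOH (1 equiv), −78 °C, 10 min; isoprene; NH4Cl; then Et3N, MeOH, rt
Reagents that add atoms: none
Why: Dissolving-metal (Birch-type) reduction of the enone: two electrons enter the C2=O/C1=C10/acylfuran π system and the C10 carbanion is protonated along the axis perpendicular to ring B in the chair–chair arrangement, from the α face, which gives the trans A/B fusion at a carbon between two quaternary centres. The hydroxyls are protected as lithium alkoxides, and the product enolate 32, conjugated into the furyl ketone, resists further reduction. On quench C1 is protonated and equilibrates to the trans B/C junction (H1 β), in which ring C spans two equatorial bonds.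

Step 22
Reactants: 33 trans-fused 4α,7β-dihydroxy 2,12-diketone (1β-H, 10α-H)
Product: 35 7β-acetoxy 2-ketone (C3=C4 restored), via diacetate 34 (not isolated)
Conditions: Ac2O, Et3N, DMAP, CH2Cl2, rt → 40 °C; then DBU, 0 °C → rt
Reagents that add atoms: acetic anhydride, CC(=O)OC(C)=O
Why: DMAP-catalysed acylation puts acetate on the hindered axial C7 alcohol and on the tertiary C4 alcohol; DBU then removes a C3 proton of the β-acetoxy ketone and acetate leaves (E1cB). Elimination can only give C3=C4 because C5 is quaternary, and enolisation toward C1 is reversible and unproductive.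

Step 23
Reactants: 35 7β-acetoxy 2-ketone (C3=C4 restored)
Product: 36 CNP0182929.1
Conditions: NaBH4, CeCl3·7H2O, MeOH, −78 °C
Reagents that add atoms: none
Why: Luche reduction; cerium-assisted borohydride attacks the C2 ketone of the ene-dione 1,2 and leaves the C12 vinylogous ester, the lactone and the acetate. Axial attack from the α face, anti to the axial C1–H, gives the equatorial 2β-alcohol trans to the C1–furan bond.

## Compound list

1 | but-2-yn-1-ol | CC#CCO | starting material
2 | (2Z)-3-(4,4,5,5-tetramethyl-1,3,2-dioxaborolan-2-yl)but-2-en-1-ol | C/C(=C\CO)B1OC(C)(C)C(C)(C)O1 | intermediate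
3 | methyl 4-bromo-3,5-dihydroxybenzoate | COC(=O)c1cc(O)c(Br)c(O)c1 | starting material
4 | methyl 4-bromo-2-formyl-3,5-dihydroxybenzoate | COC(=O)c1cc(O)c(Br)c(O)c1C=O | intermediate
5 | 2-(furan-2-yl)-4,4,5,5-tetramethyl-1,3,2-dioxaborolane | CC1(C)OB(OC1(C)C)c1ccco1 | starting material
6 | methyl 2-formyl-4-(furan-2-yl)-3,5-dihydroxybenzoate | COC(=O)c1cc(O)c(-c2ccco2)c(O)c1C=O | intermediate
7 | methyl 2-formyl-4-(furan-2-yl)-3-hydroxy-5-[(triisopropylsilyl)oxy]benzoate | COC(=O)c1cc(O[Si](C(C)C)(C(C)C)C(C)C)c(-c2ccco2)c(O)c1C=O | intermediate
8 | methyl 4-(furan-2-yl)-3-hydroxy-2-(hydroxymethyl)-5-[(triisopropylsilyl)oxy]benzoate | COC(=O)c1cc(O[Si](C(C)C)(C(C)C)C(C)C)c(-c2ccco2)c(O)c1CO | intermediate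
9 | 5-(furan-2-yl)-4-hydroxy-6-[(triisopropylsilyl)oxy]-2-benzofuran-1(3H)-one | O=C1OCc2c(O)c(-c3ccco3)c(O[Si](C(C)C)(C(C)C)C(C)C)cc12 | intermediate
10 | 5-(furan-2-yl)-1-oxo-6-[(triisopropylsilyl)oxy]-1,3-dihydro-2-benzofuran-4-yl trifluoromethanesulfonate | O=C1OCc2c(OS(=O)(=O)C(F)(F)F)c(-c3ccco3)c(O[Si](C(C)C)(C(C)C)C(C)C)cc12 | intermediate
11 | 5-(furan-2-yl)-4-[(2E)-4-hydroxybut-2-en-2-yl]-6-[(triisopropylsilyl)oxy]-2-benzofuran-1(3H)-one | C/C(=C\CO)c1c2COC(=O)c2cc(O[Si](C(C)C)(C(C)C)C(C)C)c1-c1ccco1 | intermediate
12 | propanoyl chloride | CCC(Cl)=O | starting material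
13 | (2E)-3-{5-(furan-2-yl)-1-oxo-6-[(triisopropylsilyl)oxy]-1,3-dihydro-2-benzofuran-4-yl}but-2-en-1-yl propanoate | CCC(=O)OC/C=C(\C)c1c2COC(=O)c2cc(O[Si](C(C)C)(C(C)C)C(C)C)c1-c1ccco1 | intermediate
14 | E(O) boron ketene acetal of 13 (methyl trans to O–B; boron in the (4R,5R)-1,3-bis{[3,5-bis(trifluoromethyl)phenyl]sulfonyl}-4,5-diphenyl-1,3,2-diazaborolidine ring) | C/C=C(/OB1N(S(=O)(=O)c2cc(cc(c2)C(F)(F)F)C(F)(F)F)[C@H](c2ccccc2)[C@@H](c2ccccc2)N1S(=O)(=O)c1cc(cc(c1)C(F)(F)F)C(F)(F)F)OC/C=C(\C)c1c2COC(=O)c2cc(O[Si](C(C)C)(C(C)C)C(C)C)c1-c1ccco1 | intermediate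
15 | (2S,3S)-3-{5-(furan-2-yl)-1-oxo-6-[(triisopropylsilyl)oxy]-1,3-dihydro-2-benzofuran-4-yl}-2,3-dimethylpent-4-enoic acid | C=C[C@@](C)([C@@H](C(=O)O)C)c1c2COC(=O)c2cc(O[Si](C(C)C)(C(C)C)C(C)C)c1-c1ccco1 | intermediate
16 | benzyl (2S,3S)-3-{5-(furan-2-yl)-1-oxo-6-[(triisopropylsilyl)oxy]-1,3-dihydro-2-benzofuran-4-yl}-2,3-dimethylpent-4-enoate | C=C[C@@](C)([C@@H](C(=O)OCc1ccccc1)C)c1c2COC(=O)c2cc(O[Si](C(C)C)(C(C)C)C(C)C)c1-c1ccco1 | intermediate
17 | B-alkyl-9-borabicyclo[3.3.1]nonane from 16 (boron on C12) | C(CB1C2CCCC1CCC2)[C@@](C)([C@@H](C(=O)OCc1ccccc1)C)c1c2COC(=O)c2cc(O[Si](C(C)C)(C(C)C)C(C)C)c1-c1ccco1 | intermediate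
18 | benzyl (2S,3S)-3-{5-(furan-2-yl)-1-oxo-6-[(triisopropylsilyl)oxy]-1,3-dihydro-2-benzofuran-4-yl}-5-hydroxy-2,3-dimethylpentanoate | OCC[C@@](C)([C@@H](C(=O)OCc1ccccc1)C)c1c2COC(=O)c2cc(O[Si](C(C)C)(C(C)C)C(C)C)c1-c1ccco1 | intermediate
19 | (3S,4S)-5-(benzyloxy)-3-{5-(furan-2-yl)-1-oxo-6-[(triisopropylsilyl)oxy]-1,3-dihydro-2-benzofuran-4-yl}-3,4-dimethyl-5-oxopentanoic acid | OC(=O)C[C@@](C)([C@@H](C(=O)OCc1ccccc1)C)c1c2COC(=O)c2cc(O[Si](C(C)C)(C(C)C)C(C)C)c1-c1ccco1 | intermediate
20 | acid chloride of 19 (C12 acyl chloride) | ClC(=O)C[C@@](C)([C@@H](C(=O)OCc1ccccc1)C)c1c2COC(=O)c2cc(O[Si](C(C)C)(C(C)C)C(C)C)c1-c1ccco1 | intermediate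
21 | tetracyclic keto benzyl ester: phthalide arene (C2–OTIPS) and furan bridged by C9–C11H2–C12(=O)–C13 (ring C); C9 bears CH3 and the (S)-CH(CH3)CO2Bn arm; 8S,9S | O=C1C[C@@](C)([C@@H](C(=O)OCc2ccccc2)C)c2c3COC(=O)c3cc(O[Si](C(C)C)(C(C)C)C(C)C)c2-c2occc21 | intermediate
22 | tetracyclic keto acid (as 21 with a free C7 carboxyl; 8S,9S) | O=C1C[C@@](C)([C@@H](C(=O)O)C)c2c3COC(=O)c3cc(O[Si](C(C)C)(C(C)C)C(C)C)c2-c2occc21 | intermediate
23 | acid chloride of 22 (C7 acyl chloride) | O=C1C[C@@](C)([C@@H](C(Cl)=O)C)c2c3COC(=O)c3cc(O[Si](C(C)C)(C(C)C)C(C)C)c2-c2occc21 | intermediate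
24 | diazo ketone (C7 ketone, C6 diazomethyl; 8S,9S) | O=C1C[C@@](C)([C@@H](C(=O)C=[N+]=[N-])C)c2c3COC(=O)c3cc(O[Si](C(C)C)(C(C)C)C(C)C)c2-c2occc21 | intermediate
25 | bromomethyl ketone silyl ether (C7 ketone, C6H2Br, C2–OTIPS; 8S,9S) | O=C1C[C@@](C)([C@@H](C(=O)CBr)C)c2c3COC(=O)c3cc(O[Si](C(C)C)(C(C)C)C(C)C)c2-c2occc21 | intermediate
26 | bromomethyl ketone phenol (free C2–OH; 8S,9S), the substrate of the key step | O=C1C[C@@](C)([C@@H](C(=O)CBr)C)c2c3COC(=O)c3cc(O)c2-c2occc21 | intermediate
27 | cesium phenolate of 26 | O=C1C[C@@](C)([C@@H](C(=O)CBr)C)c2c3COC(=O)c3cc([O-])c2-c2occc21.[Cs+] | intermediate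
28 | pentacyclic dienone: ring A closed by C5–C6; C7 ketone; ring B cyclohexa-2,5-dienone (C2=O, C1=C10, C3=C4); lactone, ring C ketone and furan intact; C19 β, C9 methyl β, C8 methyl β | O=C1C[C@@]23COC(=O)C2=CC(=O)C(c2occc2C(=O)C[C@@]4(C)[C@@H]1C)=C34 | intermediate
29 | 3α,4α-epoxide of 28 | O=C1C[C@@]23COC(=O)[C@@]25O[C@H]5C(=O)C(c2occc2C(=O)C[C@@]4(C)[C@@H]1C)=C34 | intermediate
30 | 4α-hydroxy ketone: C3 methylene, tertiary C4–OH, C2 enone with C1=C10, C7 ketone | O=C1C[C@@]23COC(=O)[C@]2(O)CC(=O)C(c2occc2C(=O)C[C@@]4(C)[C@@H]1C)=C34 | intermediate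
31 | 4α,7β-diol: as 30 with axial 7β-OH | O[C@@H]1C[C@@]23COC(=O)[C@]2(O)CC(=O)C(c2occc2C(=O)C[C@@]4(C)[C@@H]1C)=C34 | intermediate
32 | trilithium salt: C7 and C4 alkoxides and the C1=C2 enolate, 10α-H | [Li+].[Li+].[Li+].[O-][C@@H]1C[C@@]23COC(=O)[C@]2([O-])CC([O-])=C2c4occc4C(=O)C[C@@](C)([C@@H]1C)[C@@H]23 | intermediate
33 | trans-fused 4α,7β-dihydroxy 2,12-diketone (1β-H, 10α-H) | O[C@@H]1C[C@@]23COC(=O)[C@]2(O)CC(=O)[C@H]2c4occc4C(=O)C[C@@](C)([C@@H]1C)[C@@H]23 | intermediate
34 | 4α,7β-diacetate of 33 | CC(=O)O[C@@H]1C[C@@]23COC(=O)[C@]2(OC(C)=O)CC(=O)[C@H]2c4occc4C(=O)C[C@@](C)([C@@H]1C)[C@@H]23 | intermediate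
35 | 7β-acetoxy 2-ketone with C3=C4 (the target with C2 as ketone) | CC(=O)O[C@@H]1C[C@@]23COC(=O)C2=CC(=O)[C@H]2c4occc4C(=O)C[C@@](C)([C@@H]1C)[C@@H]23 | intermediate
36 | CNP0182929.1: 7β-acetoxy-2β-hydroxy compound; lactone C19–O–C18 on C5/C4; C3=C4; ring C ketone at C12; furan fused at C13/C16; 1β-H, 10α-H, 8β- and 9β-methyl | CC(=O)O[C@@H]1C[C@@]23COC(=O)C2=C[C@H](O)[C@H]2c4occc4C(=O)C[C@@](C)([C@@H]1C)[C@@H]23 | target

## Step count and least certain steps

Total: 23 steps. Longest linear sequence: 22 steps (3 to 36, steps 2–23); step 1 is a one-step side branch that supplies 2.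

**Step 17 (key step).** The most likely failure is intermolecular O-alkylation or oligomerisation outrunning the ring closure, if the bridged arene resists the bending that brings C6 to C5. Base-induced epimerisation at C8 during a long reaction is the second risk. The fallback replaces the anionic alkylation by a cationic one. It sets out from diazo ketone 24, isolated before HBr is added. Buffered fluoride (TBAF/AcOH) frees the phenol to give the phenolic diazo ketone F1. Trifluoroacetic acid in CH2Cl2 at 0 °C then protonates the diazo carbon, and the para carbon C5 of the neutral phenol displaces nitrogen from C6 (aryl participation), which returns to the route at 28. No base is present, so C8 is safe, and the same ring constraint fixes C5.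

**Step 9.** The rearrangement may be too slow at the low temperature that the boron enolate tolerates, because the quaternary centre forms next to a di-ortho-substituted arene; enantio- and diastereoselection may erode as the temperature is raised. The fallback gives up asymmetric induction. From 13, LiN(i-Pr)2 and Me3SiCl in THF at −78 °C give the silyl ketene acetal F2, which rearranges on heating to the racemic trimethylsilyl ester F3. Aqueous work-up gives the racemic acid, that is 15 together with its enantiomer F4. Crystallisation with 1-phenylethylamine (whichever enantiomer gives the less soluble salt with 15) separates the salt F5 of the (2S,3S) acid, and acidification returns 15.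

**Step 21.** Over-reduction of the C12 furyl ketone or of the lactone by lithium is the main risk; retro-aldol opening of ring B at the C4 alkoxide is a second. The fallback accepts the over-reduction. From 31, the reduction is run with excess lithium and t-BuOH so that the enone and the furyl ketone are both reduced, giving the C12 carbinol F6. MnO2 in CH2Cl2 then re-oxidises only the furylic alcohol and returns to the route at 33.

**Step 22.** Acylation of the tertiary C4 hydroxyl may be incomplete, and the basic medium may open ring B by a retro-aldol reaction before elimination. The fallback separates the two events and avoids base in the elimination. From 33, Ac2O and pyridine acetylate only the secondary alcohol to the 7-monoacetate F7. Burgess reagent in toluene at 50 °C then dehydrates the tertiary alcohol by syn-elimination of its sulfamate toward C3, the only carbon with hydrogen, and gives 35.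

**Step 13.** Intermolecular acylation at the more nucleophilic free α-carbon of the furan, or Lewis-acid damage to the electron-rich furan and the benzyl ester, may compete with the seven-membered closure. The fallback uses an amide-derived electrophile without a metal halide. From 19, coupling with dimethylamine (EDC) gives the dimethylamide F8. Tf2O and 2-chloropyridine activate the amide, and the furan C13 attacks in an intramolecular Vilsmeier–Haack acylation to give the iminium triflate F9. Aqueous NaHCO3 hydrolyses it to 21.

## Further compounds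

F1 | step 17 | phenolic diazo ketone (24 without the silyl group) | O=C1C[C@@](C)([C@@H](C(=O)C=[N+]=[N-])C)c2c3COC(=O)c3cc(O)c2-c2occc21
F2 | step 9 | trimethylsilyl ketene acetal of 13 (methyl trans to OSiMe3) | C/C=C(/O[Si](C)(C)C)OC/C=C(\C)c1c2COC(=O)c2cc(O[Si](C(C)C)(C(C)C)C(C)C)c1-c1ccco1
F3 | step 9 | trimethylsilyl ester of the racemic (2S*,3S*) acid (one enantiomer drawn) | C=C[C@@](C)([C@@H](C(=O)O[Si](C)(C)C)C)c1c2COC(=O)c2cc(O[Si](C(C)C)(C(C)C)C(C)C)c1-c1ccco1
F4 | step 9 | (2R,3R) acid, the enantiomer of 15 | C=C[C@](C)([C@H](C(=O)O)C)c1c2COC(=O)c2cc(O[Si](C(C)C)(C(C)C)C(C)C)c1-c1ccco1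
F5 | step 9 | 1-phenylethylammonium salt of 15 (cation drawn without its configuration) | C=C[C@@](C)([C@@H](C(=O)[O-])C)c1c2COC(=O)c2cc(O[Si](C(C)C)(C(C)C)C(C)C)c1-c1ccco1.CC([NH3+])c1ccccc1
F6 | step 21 | C12 carbinol of 33 (mixture at C12) | O[C@@H]1C[C@@]23COC(=O)[C@]2(O)CC(=O)[C@H]2c4occc4C(O)C[C@@](C)([C@@H]1C)[C@@H]23
F7 | step 22 | 7β-monoacetate of 33 (free 4α-OH) | CC(=O)O[C@@H]1C[C@@]23COC(=O)[C@]2(O)CC(=O)[C@H]2c4occc4C(=O)C[C@@](C)([C@@H]1C)[C@@H]23
F8 | step 13 | N,N-dimethylamide of 19 | CN(C)C(=O)C[C@@](C)([C@@H](C(=O)OCc1ccccc1)C)c1c2COC(=O)c2cc(O[Si](C(C)C)(C(C)C)C(C)C)c1-c1ccco1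
F9 | step 13 | cyclic iminium triflate (C12=N+Me2 in ring C) | C[N+](C)=C1C[C@@](C)([C@@H](C(=O)OCc2ccccc2)C)c2c3COC(=O)c3cc(O[Si](C(C)C)(C(C)C)C(C)C)c2-c2occc21.[O-]S(=O)(=O)C(F)(F)F
A1 | alternative 1 | C2 O-tert-butyldimethylsilyl ether of the target | CC(=O)O[C@@H]1C[C@@]23COC(=O)C2=C[C@H](O[Si](C)(C)C(C)(C)C)[C@H]2c4occc4C(=O)C[C@@](C)([C@@H]1C)[C@@H]23
A2 | alternative 1 | oxazolyl ynone: decalin lactone with 4-methyloxazol-5-yl on C1 and CH2C(=O)C≡CH on C9 | CC(=O)O[C@@H]1C[C@@]23COC(=O)C2=C[C@H](O[Si](C)(C)C(C)(C)C)[C@@H](c2ocnc2C)[C@@H]3[C@@](C)(CC(=O)C#C)[C@@H]1C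
A3 | alternative 2 | trans-decalin cycloadduct (C2 epimer, C7 ketal) | COCOC[C@@]12CC3(OCCO3)[C@@H](C)[C@](C)(CO[Si](C)(C)C(C)(C)C)[C@H]1[C@H](c4occc4C(=O)OC)[C@H](O[Si](C)(C)C(C)(C)C)C=C2C(=O)OC
A4 | alternative 2 | acyclic triene: silyloxy dienoate and E-vinylfuran in one chain | COCOC/C(CC1(OCCO1)[C@@H](C)[C@](C)(CO[Si](C)(C)C(C)(C)C)/C=C/c1occc1C(=O)OC)=C(\C=C\O[Si](C)(C)C(C)(C)C)C(=O)OC
A5 | alternative 3 | trans-decalin aldehyde ester | COC(=O)C1=C[C@H](O[Si](C)(C)C(C)(C)C)C[C@H]2[C@@]1(C=O)C[C@@H](O[Si](C)(C)C(C)(C)C)[C@@H](C)[C@]2(C)CC(OC)OC
A6 | alternative 3 | Z-α-bromoacrylate tethered to the ring A aldehyde (C5 epimers) | COC(=O)/C(Br)=C/[C@H](O[Si](C)(C)C(C)(C)C)C[C@H]1C(C=O)C[C@@H](O[Si](C)(C)C(C)(C)C)[C@@H](C)[C@]1(C)CC(OC)OC
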